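Late in Wednesday's run, out to 15.0 min, free monomer lies flat near 37.3%. Thursday's flask, with 0.22 mM of initiator against 0.33 mM, has flattened at a like level by 3.00 min, and the two differ by about the scatter.

| flask | free monomer | initiator | remark | time |
|---|---|---|---|---|
| Thursday's | 5 mM | 0.22 mM | the very flask that is asked about, followed so far |  |
| Wednesday's | 5 mM | 0.33 mM | run made earlier |  |
| flask | 5.0 mM | 0.22 mM |  | 20 min |

| run | time / min | monomer in chains / % | free monomer / % |
|---|---|---|---|
| Thursday's | 0.833 | 41.7 | 57.8 |
| Thursday's | 1.50 | 55.2 | 44.7 |
| Thursday's | 2.50 | 59.5 | 38.5 |
| Thursday's | 3.00 | 60.1 | 37.0 |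
| Thursday's | 4.00 | 60.4 | 37.6 |
| Thursday's | 5.00 | 58.3 | 38.5 |
| Thursday's | 6.00 | 62.9 | 38.1 |
| Wednesday's | 2.00 | 58.0 | 37.4 |
| Wednesday's | 4.00 | 60.6 | 37.4 |
| Wednesday's | 6.00 | 60.4 | 36.6 |
| Wednesday's | 8.00 | 61.9 | 36.5 |
| Wednesday's | 10.0 | 60.2 | 36.8 |
| Wednesday's | 12.0 | 62.1 | 39.0 |
| Wednesday's | 15.0 | 60.3 | 37.3 |

(scatter of a reading: 1 percentage point)

- the average divides the monomer in chains by the number of chains begun, living and dead together
- the numbers in the tables scatter by 1 percentage point (one standard deviation)
- the earlier runs do not show the number of chains; that part of a forecast is a guess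

- whether the average number of monomer units in a chain (chains begun, living or dead) reaches 10 by 20 min (yes / no)
- average number of monomer units in a chain (chains begun, living or dead) at 20 min

I therefore take Thursday's flask at 20 min to stand on this plateau, and I reckon in steps. Its charge of free monomer matches Wednesday's, so I average Wednesday's readings from 4.00 min onward to get U, the monomer in chains on the plateau:

U = 60.9% of 5.0 mM = 3.05 mM

The readings do not show the number of chains, so my zero of the scale is the plain case of one chain per initiator charged. This gives L₀, the full-efficiency length, which is U divided by the initiator charged: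

L₀ = 3.05 mM / 0.22 mM = 13.8

The weak link is that one chain per initiator. I reforge it with f, the chains begun per initiator charged (the initiator efficiency), so that the average length is L₀/f. If an initiator begins one chain or none, f does not pass one and L₀ is the low end of the length. That low end stands above 10, so I answer yes.

The forecast says yes and 14, and adds: “The chain count is assumed, not measured”. My low end stands on the same count.

    free monomer + initiator → living end + monomer in chains (k = 26.7 /M/s)
    free monomer + living end → monomer in chains + living end, rate k2*[living end]*[free monomer] (k = 179 /M/s)
    monomer in chains + living end → free monomer + living end, rate k3*[living end] as long as [monomer in chains] is above zero (k = 0.333 /s)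
    free monomer + initiator → spent initiator (k = 14.5 /M/s)

Thursday's flask gives yes, with an average of 21.5 units at 20.0 min. It then holds living end 0.143 mM and spent initiator 0.0774 mM, with initiator at 0%. Set against L₀, that length gives f = 0.645. Wednesday's flask has L₀ = 9.23, below 10, and at the same f its average length comes to 14.3.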